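**Retrosynthetic overview**
1. Target 16 ⇐ hydrogenolysis of pentabenzyl ether 15; the (2S) centre is secured by asymmetric transfer hydrogenation used as a kinetic resolution of racemic flavanone 14.
2. Flavanone ring C (formed last) ⇐ oxa-Michael closure of 2'-hydroxychalcone 13 ⇐ key intermolecular Claisen–Schmidt aldol condensation of biaryl methyl ketone 10 with 4-(benzyloxy)benzaldehyde 11.
3. The 8–8'' biaryl bond ⇐ Suzuki–Miyaura coupling of flavone-8-boronate 7 with MOM-protected iodoacetophenone 8.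
4. Flavone pyranone ring (formed first) ⇐ intermolecular Claisen condensation of iodoacetophenone 3 with 4-(benzyloxy)benzoyl chloride 4, then cyclodehydration.
5. Both aromatic halves ⇐ the common iodide 3 from 2',4',6'-trihydroxyacetophenone 1; iodine ortho to the free phenol fixes the 8-linkage on each side.

Assumption: the target SMILES defines only C2 (S) and not the hindered 8–8'' biaryl axis, so the route controls C2 and delivers the (2S) compound as the mixture of atropisomers about that axis; 4 and 11 are taken as commercial.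

**Step 1**
Reactants: 1 2',4',6'-trihydroxyacetophenone
Product: 2 1-[2,4-bis(benzyloxy)-6-hydroxyphenyl]ethan-1-one
Conditions: BnBr (2.1 equiv), K2CO3 (2.2 equiv), DMF, rt
Reagents that add atoms: benzyl bromide (BrCc1ccccc1)
Why: Williamson etherification takes the para phenol and one ortho phenol, while the remaining ortho phenol is deactivated by its hydrogen bond to the acetyl carbonyl.

**Step 2**
Reactants: 2 1-[2,4-bis(benzyloxy)-6-hydroxyphenyl]ethan-1-one
Product: 3 1-[4,6-bis(benzyloxy)-2-hydroxy-3-iodophenyl]ethan-1-one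
Conditions: BnMe3N·ICl2 (1.05 equiv), NaHCO3 (2 equiv), CH2Cl2/MeOH, rt
Reagents that add atoms: benzyltrimethylammonium dichloroiodate (C[N+](C)(C)Cc1ccccc1.Cl[I-]Cl)
Why: Buffered electrophilic aromatic iodination goes ortho to the free, most activating phenol, which places the halogen on the carbon that becomes C8 of each flavonoid unit (confirmed by HMBC/NOE).

**Step 3**
Reactants: 3 1-[4,6-bis(benzyloxy)-2-hydroxy-3-iodophenyl]ethan-1-one; 4 4-(benzyloxy)benzoyl chloride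
Product: 5 1-[4,6-bis(benzyloxy)-2-hydroxy-3-iodophenyl]-3-[4-(benzyloxy)phenyl]propane-1,3-dione
Conditions: LiN(SiMe3)2 (3.3 equiv), THF, −78 to −10 °C; then 4, −78 °C to rt; aq. HCl work-up
Reagents that add atoms: none
Why: Crossed intermolecular Claisen condensation: the phenoxide/enolate dianion is C-acylated by the acid chloride (any O-aroyl ester rearranges under the same base), and the third equivalent of base stores the 1,3-diketone as its enolate so it is acylated only once.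

**Step 4**
Reactants: 5 1-[4,6-bis(benzyloxy)-2-hydroxy-3-iodophenyl]-3-[4-(benzyloxy)phenyl]propane-1,3-dione
Product: 6 5,7-bis(benzyloxy)-2-[4-(benzyloxy)phenyl]-8-iodo-4H-chromen-4-one
Conditions: TsOH·H2O (0.2 equiv), toluene, 90 °C
Reagents that add atoms: none
Why: Acid-catalysed cyclodehydration (hemiketal from the ortho phenol, then loss of water) gives the aromatic 4-pyranone, and catalytic sulfonic acid leaves the benzyl ethers intact.

**Step 5**
Reactants: 6 5,7-bis(benzyloxy)-2-[4-(benzyloxy)phenyl]-8-iodo-4H-chromen-4-one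
Product: 7 5,7-bis(benzyloxy)-2-[4-(benzyloxy)phenyl]-8-(4,4,5,5-tetramethyl-1,3,2-dioxaborolan-2-yl)-4H-chromen-4-one
Conditions: B2pin2 (1.5 equiv), PdCl2(dppf) (8 mol%), KOAc (3 equiv), 1,4-dioxane, 90 °C
Reagents that add atoms: bis(pinacolato)diboron (CC1(C)OB(OC1(C)C)B1OC(C)(C)C(C)(C)O1)
Why: Miyaura borylation: oxidative addition of the aryl iodide to zerovalent palladium and acetate-assisted transmetalation with the diboron give an isolable flavone-8-boronate.

**Step 6**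
Reactants: 3 1-[4,6-bis(benzyloxy)-2-hydroxy-3-iodophenyl]ethan-1-one
Product: 8 1-[4,6-bis(benzyloxy)-3-iodo-2-(methoxymethoxy)phenyl]ethan-1-one
Conditions: NaH (1.2 equiv), DMF, 0 °C; MOMCl (1.3 equiv), 0 °C to rt
Reagents that add atoms: chloromethyl methyl ether (COCCl)
Why: O-alkylation of the sodium phenoxide (NaH breaks the chelate) masks the phenol for the cross-coupling with a group that can later be removed without touching benzyl ethers.

**Step 7**
Reactants: 7 5,7-bis(benzyloxy)-2-[4-(benzyloxy)phenyl]-8-(4,4,5,5-tetramethyl-1,3,2-dioxaborolan-2-yl)-4H-chromen-4-one (1.5 equiv); 8 1-[4,6-bis(benzyloxy)-3-iodo-2-(methoxymethoxy)phenyl]ethan-1-one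
Product: 9 8-[3-acetyl-4,6-bis(benzyloxy)-2-(methoxymethoxy)phenyl]-5,7-bis(benzyloxy)-2-[4-(benzyloxy)phenyl]-4H-chromen-4-one (racemic about the biaryl axis)
Conditions: Pd(OAc)2 (10 mol%), SPhos (20 mol%), K3PO4 (3 equiv), degassed toluene/H2O (10:1), 100 °C
Reagents that add atoms: none
Why: Suzuki–Miyaura coupling in which the bulky, electron-rich biaryl phosphine drives oxidative addition to the hindered iodide and reductive elimination to the tetra-ortho-oxygenated biaryl; MOM, benzyl, ketone and flavone tolerate aqueous phosphate.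

**Step 8**
Reactants: 9 8-[3-acetyl-4,6-bis(benzyloxy)-2-(methoxymethoxy)phenyl]-5,7-bis(benzyloxy)-2-[4-(benzyloxy)phenyl]-4H-chromen-4-one
Product: 10 8-[3-acetyl-4,6-bis(benzyloxy)-2-hydroxyphenyl]-5,7-bis(benzyloxy)-2-[4-(benzyloxy)phenyl]-4H-chromen-4-one
Conditions: 3 M aq. HCl, MeOH/THF, 50 °C
Reagents that add atoms: none
Why: Acid-catalysed acetal cleavage removes the MOM group ortho to the carbonyl (assisted by chelation) while benzyl ethers and the flavone are stable, freeing the single phenol needed for ring closure.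

**Step 9**
Reactants: 10 8-[3-acetyl-4,6-bis(benzyloxy)-2-hydroxyphenyl]-5,7-bis(benzyloxy)-2-[4-(benzyloxy)phenyl]-4H-chromen-4-one; 11 4-(benzyloxy)benzaldehyde
Product: 13 8-{4,6-bis(benzyloxy)-3-[(2E)-3-(4-benzyloxyphenyl)prop-2-enoyl]-2-hydroxyphenyl}-5,7-bis(benzyloxy)-2-[4-(benzyloxy)phenyl]-4H-chromen-4-one, via aldol β-hydroxy ketone 12 (not isolated)
Conditions: KOH (50% aq.), EtOH/THF, rt, 48 h; then dilute HCl to pH 5
Reagents that add atoms: none
Why: Claisen–Schmidt crossed aldol condensation: the methyl ketone enolate adds to the non-enolisable aldehyde and E1cB dehydration gives the E-enone, the flavone being inert to alkoxide at room temperature.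

**Step 10**
Reactants: 13 the E-chalcone from step 9
Product: 14 5,7-bis(benzyloxy)-2-[4-(benzyloxy)phenyl]-8-{(2RS)-5,7-bis(benzyloxy)-2-[4-(benzyloxy)phenyl]-4-oxo-3,4-dihydro-2H-chromen-8-yl}-4H-chromen-4-one
Conditions: NaOAc (5 equiv), EtOH/THF, reflux
Reagents that add atoms: none
Why: Intramolecular oxa-Michael addition of the only free phenol to the enone is driven to the flavanone by the twisting 6'-benzyloxy group; it can give only the 8-linked isomer and forms C2 as a racemate.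

**Step 11**
Reactants: 14 racemic pentabenzyl flavanone–flavone
Product: 15 5,7-bis(benzyloxy)-2-[4-(benzyloxy)phenyl]-8-{(2S)-5,7-bis(benzyloxy)-2-[4-(benzyloxy)phenyl]-4-oxo-3,4-dihydro-2H-chromen-8-yl}-4H-chromen-4-one
Conditions: RhCl[(R,R)-TsDPEN]Cp* (2 mol%), HCO2H/Et3N (5:2), EtOAc, 25–40 °C, stopped at about 55% conversion (chiral HPLC); chromatography
Reagents that add atoms: none
Why: Noyori-type asymmetric transfer hydrogenation run as a kinetic resolution: the (R,R) catalyst forms 4R carbinols, which only the (2R)-flavanone can give as its favoured cis-(2R,4R)-flavan-4-ol, so the unreacted (2S)-ketone is recovered in high ee while the vinylogous-ester flavone carbonyl is not reduced.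

**Step 12**
Reactants: 15 (2S)-pentabenzyl flavanone–flavone
Product: 16 8-[(2S)-5,7-dihydroxy-2-(4-hydroxyphenyl)-4-oxo-3,4-dihydro-2H-chromen-8-yl]-5,7-dihydroxy-2-(4-hydroxyphenyl)-4H-chromen-4-one
Conditions: H2 (1 atm), Pd/C (10 wt%), THF/MeOH (1:1), rt, stopped at full debenzylation
Reagents that add atoms: none
Why: Hydrogenolysis of the five benzyl aryl ethers is neutral, so C2 (which epimerises only by base-induced ring opening) keeps its S configuration, and the flavone alkene and aryl ketone survive at atmospheric pressure.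

**Compound list**
1 | 2',4',6'-trihydroxyacetophenone | CC(=O)c1c(O)cc(O)cc1O | starting material
2 | 1-[2,4-bis(benzyloxy)-6-hydroxyphenyl]ethan-1-one | CC(=O)c1c(O)cc(OCc2ccccc2)cc1OCc1ccccc1 | intermediate
3 | 1-[4,6-bis(benzyloxy)-2-hydroxy-3-iodophenyl]ethan-1-one | CC(=O)c1c(O)c(I)c(OCc2ccccc2)cc1OCc1ccccc1 | intermediate
4 | 4-(benzyloxy)benzoyl chloride | O=C(Cl)c1ccc(OCc2ccccc2)cc1 | starting material
5 | 1-[4,6-bis(benzyloxy)-2-hydroxy-3-iodophenyl]-3-[4-(benzyloxy)phenyl]propane-1,3-dione | O=C(CC(=O)c1ccc(OCc2ccccc2)cc1)c1c(O)c(I)c(OCc2ccccc2)cc1OCc1ccccc1 | intermediate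
6 | 5,7-bis(benzyloxy)-2-[4-(benzyloxy)phenyl]-8-iodo-4H-chromen-4-one | O=c1cc(-c2ccc(OCc3ccccc3)cc2)oc2c(I)c(OCc3ccccc3)cc(OCc3ccccc3)c12 | intermediate
7 | 5,7-bis(benzyloxy)-2-[4-(benzyloxy)phenyl]-8-(4,4,5,5-tetramethyl-1,3,2-dioxaborolan-2-yl)-4H-chromen-4-one | O=c1cc(-c2ccc(OCc3ccccc3)cc2)oc2c(B3OC(C)(C)C(C)(C)O3)c(OCc3ccccc3)cc(OCc3ccccc3)c12 | intermediate
8 | 1-[4,6-bis(benzyloxy)-3-iodo-2-(methoxymethoxy)phenyl]ethan-1-one | CC(=O)c1c(OCOC)c(I)c(OCc2ccccc2)cc1OCc1ccccc1 | intermediate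
9 | 8-[3-acetyl-4,6-bis(benzyloxy)-2-(methoxymethoxy)phenyl]-5,7-bis(benzyloxy)-2-[4-(benzyloxy)phenyl]-4H-chromen-4-one (axis racemic) | CC(=O)c1c(OCOC)c(-c2c(OCc3ccccc3)cc(OCc3ccccc3)c3c(=O)cc(-c4ccc(OCc5ccccc5)cc4)oc23)c(OCc2ccccc2)cc1OCc1ccccc1 | intermediate
10 | 8-[3-acetyl-4,6-bis(benzyloxy)-2-hydroxyphenyl]-5,7-bis(benzyloxy)-2-[4-(benzyloxy)phenyl]-4H-chromen-4-one (axis racemic) | CC(=O)c1c(O)c(-c2c(OCc3ccccc3)cc(OCc3ccccc3)c3c(=O)cc(-c4ccc(OCc5ccccc5)cc4)oc23)c(OCc2ccccc2)cc1OCc1ccccc1 | intermediate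
11 | 4-(benzyloxy)benzaldehyde | O=Cc1ccc(OCc2ccccc2)cc1 | starting material
12 | 8-{4,6-bis(benzyloxy)-3-[3-(4-benzyloxyphenyl)-3-hydroxypropanoyl]-2-hydroxyphenyl}-5,7-bis(benzyloxy)-2-[4-(benzyloxy)phenyl]-4H-chromen-4-one (racemic carbinol, not isolated) | OC(CC(=O)c1c(O)c(-c2c(OCc3ccccc3)cc(OCc3ccccc3)c3c(=O)cc(-c4ccc(OCc5ccccc5)cc4)oc23)c(OCc2ccccc2)cc1OCc1ccccc1)c1ccc(OCc2ccccc2)cc1 | intermediate
13 | 8-{4,6-bis(benzyloxy)-3-[(2E)-3-(4-benzyloxyphenyl)prop-2-enoyl]-2-hydroxyphenyl}-5,7-bis(benzyloxy)-2-[4-(benzyloxy)phenyl]-4H-chromen-4-one | O=C(/C=C/c1ccc(OCc2ccccc2)cc1)c1c(O)c(-c2c(OCc3ccccc3)cc(OCc3ccccc3)c3c(=O)cc(-c4ccc(OCc5ccccc5)cc4)oc23)c(OCc2ccccc2)cc1OCc1ccccc1 | intermediate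
14 | 5,7-bis(benzyloxy)-2-[4-(benzyloxy)phenyl]-8-{(2RS)-5,7-bis(benzyloxy)-2-[4-(benzyloxy)phenyl]-4-oxo-3,4-dihydro-2H-chromen-8-yl}-4H-chromen-4-one | O=C1CC(c2ccc(OCc3ccccc3)cc2)Oc2c1c(OCc1ccccc1)cc(OCc1ccccc1)c2-c1c(OCc2ccccc2)cc(OCc2ccccc2)c2c(=O)cc(-c3ccc(OCc4ccccc4)cc3)oc12 | intermediate
15 | 5,7-bis(benzyloxy)-2-[4-(benzyloxy)phenyl]-8-{(2S)-5,7-bis(benzyloxy)-2-[4-(benzyloxy)phenyl]-4-oxo-3,4-dihydro-2H-chromen-8-yl}-4H-chromen-4-one | O=C1C[C@@H](c2ccc(OCc3ccccc3)cc2)Oc2c1c(OCc1ccccc1)cc(OCc1ccccc1)c2-c1c(OCc2ccccc2)cc(OCc2ccccc2)c2c(=O)cc(-c3ccc(OCc4ccccc4)cc3)oc12 | intermediate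
16 | 8-[(2S)-5,7-dihydroxy-2-(4-hydroxyphenyl)-4-oxo-3,4-dihydro-2H-chromen-8-yl]-5,7-dihydroxy-2-(4-hydroxyphenyl)-4H-chromen-4-one | O=C1C[C@@H](c2ccc(O)cc2)Oc2c1c(O)cc(O)c2-c1c(O)cc(O)c2c(=O)cc(-c3ccc(O)cc3)oc12 | target

**Totals**
Total step count: 12. Longest linear sequence: 11 steps (1 → 2 → 3 → 5 → 6 → 7 → 9 → 10 → 13 → 14 → 15 → 16).

**Three steps most likely to fail, each with a fallback**

Step 7 (tetra-ortho-oxygenated Suzuki coupling; protodeboronation of 7 or no coupling). The fallback sets out from 8 and comes back at 10, and makes steps 3 to 5 unnecessary. Ullmann homocoupling of 8 (activated Cu powder, DMF, 150 °C) gives the symmetric biaryl 1,1'-[4,4',6,6'-tetrakis(benzyloxy)-2,2'-bis(methoxymethoxy)biphenyl-3,3'-diyl]di(ethan-1-one) F1. Aqueous HCl in MeOH/THF removes both MOM groups to give 1,1'-[4,4',6,6'-tetrakis(benzyloxy)-2,2'-dihydroxybiphenyl-3,3'-diyl]di(ethan-1-one) F2. A deliberately sub-stoichiometric intermolecular Claisen condensation (LiN(SiMe3)2, 6 equiv, THF, then 0.9 equiv of 4) acylates one methyl ketone only, giving 1-[3'-acetyl-4,4',6,6'-tetrakis(benzyloxy)-2,2'-dihydroxybiphenyl-3-yl]-3-[4-(benzyloxy)phenyl]propane-1,3-dione F3, with unreacted bis-ketone recycled. TsOH-catalysed cyclodehydration of the diketone then gives 10.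

Step 11 (kinetic resolution may be slow or unselective on this hindered, atropisomeric substrate, and caps the yield at one half). The fallback sets out from 10 and comes back at 15, replacing steps 9 to 11 by an enantioselective ring closure. C-tert-butoxycarbonylation of the methyl ketone (LiN(SiMe3)2, 3.3 equiv, then Boc2O) gives tert-butyl 3-[4,6-bis(benzyloxy)-3-{5,7-bis(benzyloxy)-2-[4-(benzyloxy)phenyl]-4-oxo-4H-chromen-8-yl}-2-hydroxyphenyl]-3-oxopropanoate F4. Knoevenagel condensation with 11 (piperidine/AcOH, toluene, molecular sieves) gives tert-butyl 2-[4,6-bis(benzyloxy)-3-{5,7-bis(benzyloxy)-2-[4-(benzyloxy)phenyl]-4-oxo-4H-chromen-8-yl}-2-hydroxybenzoyl]-3-[4-(benzyloxy)phenyl]prop-2-enoate F5. A cinchona-derived bifunctional thiourea (10 mol%, toluene, −25 °C) catalyses the oxa-Michael closure to tert-butyl (2S)-5,7-bis(benzyloxy)-2-[4-(benzyloxy)phenyl]-8-{5,7-bis(benzyloxy)-2-[4-(benzyloxy)phenyl]-4-oxo-4H-chromen-8-yl}-4-oxo-3,4-dihydro-2H-chromene-3-carboxylate F6. The quinine- or quinidine-derived pseudoenantiomer that gives 2S is chosen on a monomeric model. TsOH in toluene at 80 °C then cleaves the ester and decarboxylates to 15.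

Step 12 (over-reduction: saturation of the flavone alkene or hydrogenolysis of the benzylic C2–O bond of the flavanone). The fallback sets out from 15 and comes back at 16. All five benzyl ethers are removed by Lewis-acid dealkylation with BCl3 and pentamethylbenzene as cation scavenger (CH2Cl2, −78 °C, MeOH quench), which involves no hydrogen and no base. It makes no new compound (none F0).

**Further compounds**
F1 | step 7 | 1,1'-[4,4',6,6'-tetrakis(benzyloxy)-2,2'-bis(methoxymethoxy)biphenyl-3,3'-diyl]di(ethan-1-one) | CC(=O)c1c(OCOC)c(-c2c(OCOC)c(C(C)=O)c(OCc3ccccc3)cc2OCc2ccccc2)c(OCc2ccccc2)cc1OCc1ccccc1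
F2 | step 7 | 1,1'-[4,4',6,6'-tetrakis(benzyloxy)-2,2'-dihydroxybiphenyl-3,3'-diyl]di(ethan-1-one) | CC(=O)c1c(O)c(-c2c(O)c(C(C)=O)c(OCc3ccccc3)cc2OCc2ccccc2)c(OCc2ccccc2)cc1OCc1ccccc1
F3 | step 7 | 1-[3'-acetyl-4,4',6,6'-tetrakis(benzyloxy)-2,2'-dihydroxybiphenyl-3-yl]-3-[4-(benzyloxy)phenyl]propane-1,3-dione | CC(=O)c1c(O)c(-c2c(O)c(C(=O)CC(=O)c3ccc(OCc4ccccc4)cc3)c(OCc3ccccc3)cc2OCc2ccccc2)c(OCc2ccccc2)cc1OCc1ccccc1
F4 | step 11 | tert-butyl 3-[4,6-bis(benzyloxy)-3-{5,7-bis(benzyloxy)-2-[4-(benzyloxy)phenyl]-4-oxo-4H-chromen-8-yl}-2-hydroxyphenyl]-3-oxopropanoate | CC(C)(C)OC(=O)CC(=O)c1c(O)c(-c2c(OCc3ccccc3)cc(OCc3ccccc3)c3c(=O)cc(-c4ccc(OCc5ccccc5)cc4)oc23)c(OCc2ccccc2)cc1OCc1ccccc1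
F5 | step 11 | tert-butyl 2-[4,6-bis(benzyloxy)-3-{5,7-bis(benzyloxy)-2-[4-(benzyloxy)phenyl]-4-oxo-4H-chromen-8-yl}-2-hydroxybenzoyl]-3-[4-(benzyloxy)phenyl]prop-2-enoate (E/Z mixture) | CC(C)(C)OC(=O)C(=Cc1ccc(OCc2ccccc2)cc1)C(=O)c1c(O)c(-c2c(OCc3ccccc3)cc(OCc3ccccc3)c3c(=O)cc(-c4ccc(OCc5ccccc5)cc4)oc23)c(OCc2ccccc2)cc1OCc1ccccc1
F6 | step 11 | tert-butyl (2S)-5,7-bis(benzyloxy)-2-[4-(benzyloxy)phenyl]-8-{5,7-bis(benzyloxy)-2-[4-(benzyloxy)phenyl]-4-oxo-4H-chromen-8-yl}-4-oxo-3,4-dihydro-2H-chromene-3-carboxylate (C3 epimers) | CC(C)(C)OC(=O)C1C(=O)c2c(OCc3ccccc3)cc(OCc3ccccc3)c(-c3c(OCc4ccccc4)cc(OCc4ccccc4)c4c(=O)cc(-c5ccc(OCc6ccccc6)cc5)oc34)c2O[C@@H]1c1ccc(OCc2ccccc2)cc1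
F0 | step 12 | none | none
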